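Your vessel is a closed, stirred tank at constant temperature, and it works like two decaying feeds: Z turns into D, L turns into J, and E appears when a D meets a J. Meanwhile D can fall away to X, and J can pair off to G.

| setting | ochre | amber | birch | maple | alder |
|---|---|---|---|---|---|
| Z | 0.10 M | 0.10 M | 0.10 M | 0.10 M | 0.10 M |
| L | 0.074 M | 0.17 M | 0.110 M | 0.110 M | 0.110 M |
| temperature | −25 °C | 0 °C | 0 °C | 20 °C | −20 °C |
| remark | run made earlier | run made earlier |  |  |  |
| time |  |  | 12 min | 12 min | 12 min |

| run | time / min | E / % | Z / % |
|---|---|---|---|
| ochre | 3.00 | 0.7 | 98.1 |
| ochre | 8.00 | 1.5 | 95.0 |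
| ochre | 20.0 | 2.7 | 86.4 |
| ochre | 50.0 | 12.1 | 71.4 |
| amber | 4.00 | 25.6 | 57.8 |
| amber | 8.00 | 40.1 | 31.4 |
| amber | 10.0 | 43.2 | 24.9 |
| amber | 15.0 | 44.1 | 11.9 |

(readings scatter by 1 percentage point)

* which flask leads in amount of E, in percent of the Z charged ("all alike" within 1.5 percentage points) (birch / maple / alder / all alike)
* how much E is there at the end, in percent of the Z charged: birch
* how much E is there at the end, in percent of the Z charged: maple
* how much E is there at the end, in percent of the Z charged: alder

- the analysis behind the earlier runs scatters by 1 percentage point, standard deviation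
- reactions considered so far: Z -> D; L -> J; D + J -> E; 2 J -> G; D -> X

Start with the clock. In amber a reading of 11.9% of Z stands at 15.0 min, so first-order decay gives a constant, read from that one reading, of 0.142 min⁻¹, and birch, at the same temperature, should have consumed 81.8% of its Z by 12 min.

Next comes the split. Amber holds about 43.6% of E at that time, the mean of the readings on either side, so its capture odds are 1.14: E formed divided by Z consumed but not in E. This is a selectivity written as odds. Carried over unchanged, they would make birch copy amber's 43.6%.

That link is weak, so reforge it. At one temperature, D is caught at a rate that follows the level of J, so the odds follow J too. Late in amber, the readings show E gaining 0.9 percentage points while Z loses 13 points, which I read as J's supply fading, and E then holds a quarter of the L charged. I take pairing as J's main drain, and that is my assumption. A J pool fed in proportion to L and drained by pairing sits, in the steady-state approximation, in proportion to the square root of L. Correcting amber's odds by that square root means multiplying by 0.804, which gives 0.921 for birch and, by my reckoning, 39.2% of E.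

The forecast differs from my figure for birch: it names birch as the leader with 32% there, 28% in maple and 4% in alder, arguing that “the supply should end sooner”.

The flasks give 39.1% in birch, 32.4% in maple and 5.93% in alder, so birch leads.

    Z → D (k = 0.00240 s⁻¹, Ea = 70.0 kJ mol⁻¹)
    L → J (k = 0.00340 s⁻¹, Ea = 80.0 kJ mol⁻¹)
    D + J → E (k = 5.20 M⁻¹ s⁻¹, Ea = 49.0 kJ mol⁻¹)
    2 J → G (k = 5.80 M⁻¹ s⁻¹, Ea = 50.0 kJ mol⁻¹)
    D → X (k = 0.0150 s⁻¹, Ea = 77.0 kJ mol⁻¹)
    (constants at 0 °C)

Birch's odds at 12 min come to 0.905. In maple at 0.308 min, J goes to G 2.4 times as fast as it goes to E, and D goes to X 1.2 times as fast as it goes to E. Now take amber at 15.0 min, with 47.4% of E without the scatter, and cut its L to birch's charge: the corrected odds are 0.937, which give 42.6% of E, and that flask holds 41.0%.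

The runs stem from a simulated flask on assumed constants; the scatter is artificial.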